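The whole plan depends on cutting the ten-membered carbocycle at C7–C8 (germacrane numbering). The feature exploited is the homoallylic alcohol array O–C8–C7–C11=C13. In it, C7 is the β-position of the γ-lactone ring and C11=C13 is its exocyclic methylene. Read backwards, this is an allyl metal at C13 of a butenolide that has attacked an aldehyde with allylic transposition. One indium Barbier reaction thus makes C7–C8, closes the carbocycle, generates the α-methylene lactone and creates C7 and C8. C8 emerges 8S and is inverted during angeloylation. The precursor is a (5S,6S)-3-(bromomethyl)butenolide whose C6 side chain holds the C5 silyl ether, C4 methylene, E enoate and a freshly released C8 aldehyde.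

Key step: step 13

Assumption 1: the ring closure is taken to follow the closed chair that governs intermolecular additions of 3-(metallomethyl)butenolides. Because C13 and C6 are trans across C11=C7, this gives the anti adduct (8S, H7 trans to H8), so the 8R acyloxy centre of the target is made by inversion in step 14.
Assumption 2: the facial sense of the pinene-derived borane in step 7 is assigned by analogy with simple aldehydes (reagent from (−)-α-pinene, Re-face attack). Should it prove opposite, the antipodal reagent would be used.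
Germacrane numbering is used throughout: C1=C10 enoate alkene, C14 ester carbon, C15 methylene on C4, C11–C13 lactone carbons. TBDPS = tert-butyldiphenylsilyl, MOM = methoxymethyl, Ipc = isopinocampheyl.

Step 1
Reactants: 1 hex-5-en-1-ol
Product: 2 hex-5-enal
Conditions: TEMPO (cat.), PhI(OAc)2, CH2Cl2, rt
Reagents that add atoms: none
Why: The oxoammonium-catalysed (TEMPO) alcohol oxidation stops at the aldehyde and leaves the terminal alkene alone.

Step 2
Reactants: 3 methyl 2-(diethoxyphosphoryl)acetate; 4 2-bromo-1,1-dimethoxyethane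
Product: 5 methyl 2-(diethoxyphosphoryl)-4,4-dimethoxybutanoate (racemic)
Conditions: NaH, DMF, 0 °C; then 4, NaI (cat.), 90 °C
Reagents that add atoms: none
Why: This is an SN2 C-alkylation of the stabilised phosphonoacetate anion, with iodide catalysis and heat compensating for the sluggish β,β-dialkoxy bromide, and it is a standard way to α-substituted Horner–Wadsworth–Emmons reagents.

Step 3
Reactants: 5 methyl 2-(diethoxyphosphoryl)-4,4-dimethoxybutanoate; 2 hex-5-enal
Product: 6 methyl (2E)-2-(2,2-dimethoxyethyl)octa-2,7-dienoate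
Conditions: LiOtBu, hexane–THF, 0 °C to rt
Reagents that add atoms: none
Why: In this Horner–Wadsworth–Emmons olefination the diethyl phosphonate, lithium counter-ion and weakly polar medium favour reversible addition and hence the thermodynamic E enoate (C2 trans to CO2Me and cis to C9), and the minor Z isomer is to be removed by chromatography.

Step 4
Reactants: 6 methyl (2E)-2-(2,2-dimethoxyethyl)octa-2,7-dienoate
Product: 8 methyl (2E)-2-(2,2-dimethoxyethyl)-7-oxohept-2-enoate, via vicinal diol 7 (not isolated)
Conditions: OsO4 (cat.), NaIO4, 2,6-lutidine, dioxane–H2O, rt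
Reagents that add atoms: osmium tetroxide, O=[Os](=O)(=O)=O; sodium periodate (restores the oxygen on osmium), [Na+].[O-]I(=O)(=O)=O
Why: In this Lemieux–Johnson cleavage OsO4 attacks the electron-rich monosubstituted alkene much faster than the electron-poor trisubstituted enoate, and the buffered medium spares the acetal.

Step 5
Reactants: 8 methyl (2E)-2-(2,2-dimethoxyethyl)-7-oxohept-2-enoate
Product: 9 methyl (2E)-2-(2,2-dimethoxyethyl)-6-formylhepta-2,6-dienoate
Conditions: 37% aq. HCHO, pyrrolidine (10 mol%), propionic acid (10 mol%), iPrOH, 45 °C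
Reagents that add atoms: formaldehyde, C=O
Why: The amine/acid-catalysed Mannich condensation and elimination (organocatalytic α-methylenation of aldehydes) places C15 on C4, the only aldehyde α-carbon, under conditions too mild for ester or acetal.

Step 6
Reactants: 10 prop-2-en-1-ol
Product: 11 3-(methoxymethoxy)prop-1-ene
Conditions: CH2(OMe)2 (excess), LiBr (cat.), TsOH·H2O (cat.), rt
Reagents that add atoms: dimethoxymethane, COCOC
Why: Acid-catalysed acetal exchange with excess dimethoxymethane gives the MOM ether without chloromethyl methyl ether.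

Step 7
Reactants: 11 3-(methoxymethoxy)prop-1-ene; 9 methyl (2E)-2-(2,2-dimethoxyethyl)-6-formylhepta-2,6-dienoate
Product: 16 methyl (2E,7S,8S)-2-(2,2-dimethoxyethyl)-7-hydroxy-8-(methoxymethoxy)-6-methylidenedeca-2,9-dienoate, via alkoxyallyllithium 12 (not isolated), via borate complex 13 (not isolated), via allylborane 14 (not isolated), via borinate ester 15 (not isolated)
Conditions: 11, sBuLi, THF, −78 °C; (+)-Ipc2BOMe; BF3·OEt2; then 9, −78 °C; HOCH2CH2NH2, Et2O, rt
Reagents that add atoms: none
Why: In this Brown alkoxyallylboration through a closed chair the Z geometry of the γ-alkoxyallylborane gives the 5,6-syn relationship and the Ipc groups from (−)-α-pinene direct attack to the Re face of the aldehyde, which sets 5S and 6S, while ester and acetal are inert at −78 °C.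

Step 8
Reactants: 16 methyl (2E,7S,8S)-2-(2,2-dimethoxyethyl)-7-hydroxy-8-(methoxymethoxy)-6-methylidenedeca-2,9-dienoate
Product: 17 methyl (2E,7S,8S)-7-(tert-butyldiphenylsilyloxy)-2-(2,2-dimethoxyethyl)-8-(methoxymethoxy)-6-methylidenedeca-2,9-dienoate
Conditions: TBDPSCl, imidazole, DMAP (cat.), DMF, 40 °C
Reagents that add atoms: tert-butyl(chloro)diphenylsilane, CC(C)(C)[Si](Cl)(c1ccccc1)c1ccccc1
Why: This is a standard silylation of the only free hydroxyl, and TBDPS is chosen because it outlasts the two acidic steps ahead and adds bulk to the C6 side chain for the facial control of step 13.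

Step 9
Reactants: 17 methyl (2E,7S,8S)-7-(tert-butyldiphenylsilyloxy)-2-(2,2-dimethoxyethyl)-8-(methoxymethoxy)-6-methylidenedeca-2,9-dienoate
Product: 18 methyl (2E,7S,8S)-7-(tert-butyldiphenylsilyloxy)-2-(2,2-dimethoxyethyl)-8-hydroxy-6-methylidenedeca-2,9-dienoate
Conditions: AcCl (10 mol%), MeOH, 40 °C
Reagents that add atoms: none
Why: Acid-catalysed transacetalisation hands the MOM group to methanol, whereas the C8 dimethyl acetal only exchanges degenerately with the solvent and the TBDPS ether and methyl ester are stable.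

Step 10
Reactants: 18 methyl (2E,7S,8S)-7-(tert-butyldiphenylsilyloxy)-2-(2,2-dimethoxyethyl)-8-hydroxy-6-methylidenedeca-2,9-dienoate; 19 2-(bromomethyl)prop-2-enoic acid
Product: 20 methyl (2E,7S,8S)-8-[2-(bromomethyl)prop-2-enoyloxy]-7-(tert-butyldiphenylsilyloxy)-2-(2,2-dimethoxyethyl)-6-methylidenedeca-2,9-dienoate
Conditions: 19, DCC, DMAP (5 mol%), CH2Cl2, 0 °C to rt
Reagents that add atoms: none
Why: The Steglich esterification brings in C11, C12 and C13 with the bromide already in place, so the base-sensitive butenolide never needs later functionalisation, and DMAP is kept to a trace because it can quaternise the allylic bromide.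

Step 11
Reactants: 20 methyl (2E,7S,8S)-8-[2-(bromomethyl)prop-2-enoyloxy]-7-(tert-butyldiphenylsilyloxy)-2-(2,2-dimethoxyethyl)-6-methylidenedeca-2,9-dienoate
Product: 21 methyl (2E,7S)-7-[(2S)-4-(bromomethyl)-5-oxo-2,5-dihydrofuran-2-yl]-7-(tert-butyldiphenylsilyloxy)-2-(2,2-dimethoxyethyl)-6-methylidenehept-2-enoate
Conditions: second-generation Grubbs catalyst (H2IMes)(PCy3)Cl2Ru=CHPh (5 mol%), CH2Cl2, reflux, 5 mM
Reagents that add atoms: none
Why: Ring-closing metathesis of an allylic 2-(bromomethyl)acrylate is a known entry to 3-(bromomethyl)furan-2(5H)-ones; the catalyst loads on the terminal vinyl group and closes the five-membered ring, while C4=C15 (which could only give a four-membered or a tetrasubstituted six-membered ring) and the trisubstituted enoate stay out, and C6 is untouched.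

Step 12
Reactants: 21 methyl (2E,7S)-7-[(2S)-4-(bromomethyl)-5-oxo-2,5-dihydrofuran-2-yl]-7-(tert-butyldiphenylsilyloxy)-2-(2,2-dimethoxyethyl)-6-methylidenehept-2-enoate
Product: 22 methyl (2E,7S)-7-[(2S)-4-(bromomethyl)-5-oxo-2,5-dihydrofuran-2-yl]-7-(tert-butyldiphenylsilyloxy)-6-methylidene-2-(2-oxoethyl)hept-2-enoate
Conditions: SiO2, 10% aq. oxalic acid, CH2Cl2, rt; filtered and carried on directly
Reagents that add atoms: water, O
Why: Heterogeneous hydrolysis of the dimethyl acetal by a weak acid on wet silica should release the β,γ-unsaturated aldehyde without drawing C1=C10 into conjugation, and it leaves TBDPS ether, allylic bromide and lactone intact.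

Step 13
Reactants: 22 methyl (2E,7S)-7-[(2S)-4-(bromomethyl)-5-oxo-2,5-dihydrofuran-2-yl]-7-(tert-butyldiphenylsilyloxy)-6-methylidene-2-(2-oxoethyl)hept-2-enoate
Product: 24 methyl (1(10)E,5S,6S,7R,8S)-5-(tert-butyldiphenylsilyloxy)-8-hydroxygermacra-1(10),4(15),11(13)-trien-12,6-olid-14-oate, via allylindium bromide 23 (not isolated)
Conditions: In powder (5 equiv), THF–H2O 4:1, 25 °C, 22 added by syringe pump over 10 h, final 1 mM
Reagents that add atoms: none
Why: Indium metal adds oxidatively to the C13–Br bond, the metal of the resulting allylindium binds the aldehyde oxygen, and carbon–carbon bond formation occurs at the remote allyl terminus C7 (SE2′) inside a chair made of In, C13, C11, C7, C8 and O8, which leaves C11=C13 as the new alkene. The closest known reaction types are the indium- or zinc-mediated Barbier γ-allylation of aldehydes (β,γ-unsaturated ones included) by 3-(bromomethyl)furan-2(5H)-ones and the macrocyclic Barbier closure of ten-membered germacrane rings from 2-(bromomethyl)acrylates, which this step merges. The ten-membered carbocycle closes in the 10-exo-trig mode, with O8 and C11 both remaining outside the new ring. C7 (R) is controlled by C6, because the aldehyde reaches the butenolide face opposite the bulky CH(OTBDPS) side chain, which gives the trans-fused lactone. C8 (S) is controlled by the chair: the five-membered ring locks C13 and C6 trans across C11=C7, so with C9 equatorial the anti adduct results, that is O8 trans to C11 and H7 trans to H8 on the new ring, as in the intermolecular cases. The step needs γ- rather than α-attack, secured by the cyclic transition state, and cyclisation rather than oligomerisation, secured by slow addition at high dilution, while the neutral aqueous medium protonates the C8 alkoxide before it can attack C12 and is too mild to move C1=C10.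

Step 14
Reactants: 24 methyl (1(10)E,5S,6S,7R,8S)-5-(tert-butyldiphenylsilyloxy)-8-hydroxygermacra-1(10),4(15),11(13)-trien-12,6-olid-14-oate; 25 angelic acid ((2Z)-2-methylbut-2-enoic acid)
Product: 26 methyl (1(10)E,5S,6S,7R,8R)-8-[(2Z)-2-methylbut-2-enoyloxy]-5-(tert-butyldiphenylsilyloxy)germacra-1(10),4(15),11(13)-trien-12,6-olid-14-oate
Conditions: PPh3 and DIAD premixed, toluene, 0 °C; then 25 and 24, 0 °C to rt
Reagents that add atoms: none
Why: In this Mitsunobu esterification SN2 displacement of the C8 oxyphosphonium ion by angelate inverts 8S to the required 8R (H7 cis to H8) under neutral conditions that need no activated angeloyl species and so should keep the Z alkene, and premixing leaves no free phosphine for the α-methylene lactone.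

Step 15
Reactants: 26 methyl (1(10)E,5S,6S,7R,8R)-8-[(2Z)-2-methylbut-2-enoyloxy]-5-(tert-butyldiphenylsilyloxy)germacra-1(10),4(15),11(13)-trien-12,6-olid-14-oate
Product: 27 CNP0163095.1 (target)
Conditions: HF·pyridine, pyridine, THF, 0 °C to rt
Reagents that add atoms: none
Why: Fluoride-mediated desilylation in a mildly acidic medium avoids the basic fluoride sources that could add to the α-methylene lactone or trigger acyl migration and translactonisation.

Compound list
1 | hex-5-en-1-ol | C=CCCCCO | starting material
2 | hex-5-enal | C=CCCCC=O | intermediate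
3 | methyl 2-(diethoxyphosphoryl)acetate | CCOP(=O)(CC(=O)OC)OCC | starting material
4 | 2-bromo-1,1-dimethoxyethane | COC(CBr)OC | starting material
5 | methyl 2-(diethoxyphosphoryl)-4,4-dimethoxybutanoate, racemic | CCOP(=O)(OCC)C(CC(OC)OC)C(=O)OC | intermediate
6 | methyl (2E)-2-(2,2-dimethoxyethyl)octa-2,7-dienoate | COC(OC)C/C(C(=O)OC)=C\CCCC=C | intermediate
7 | methyl (2E)-2-(2,2-dimethoxyethyl)-7,8-dihydroxyoct-2-enoate, racemic diol | COC(OC)C/C(C(=O)OC)=C\CCCC(O)CO | intermediate (not isolated)
8 | methyl (2E)-2-(2,2-dimethoxyethyl)-7-oxohept-2-enoate | COC(OC)C/C(C(=O)OC)=C\CCCC=O | intermediate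
9 | methyl (2E)-2-(2,2-dimethoxyethyl)-6-formylhepta-2,6-dienoate (C5 enal) | COC(OC)C/C(C(=O)OC)=C\CCC(=C)C=O | intermediate
10 | prop-2-en-1-ol | C=CCO | starting material
11 | 3-(methoxymethoxy)prop-1-ene | C=CCOCOC | intermediate
12 | [(Z)-3-(methoxymethoxy)prop-2-enyl]lithium | [Li]C/C=C\OCOC | intermediate (not isolated)
13 | lithium methoxy[(Z)-3-(methoxymethoxy)prop-2-enyl]bis(isopinocampheyl)borate, Ipc from (−)-α-pinene | [Li+].COCO/C=C\C[B-](OC)([C@H]1C[C@H]2C[C@@H]([C@@H]1C)C2(C)C)[C@H]1C[C@H]2C[C@@H]([C@@H]1C)C2(C)C | intermediate (not isolated)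
14 | [(Z)-3-(methoxymethoxy)prop-2-enyl]bis(isopinocampheyl)borane | COCO/C=C\CB([C@H]1C[C@H]2C[C@@H]([C@@H]1C)C2(C)C)[C@H]1C[C@H]2C[C@@H]([C@@H]1C)C2(C)C | intermediate (not isolated)
15 | C5 O-bis(isopinocampheyl)boryl derivative of 16 | COC(OC)C/C(C(=O)OC)=C\CCC(=C)[C@H](OB([C@H]1C[C@H]2C[C@@H]([C@@H]1C)C2(C)C)[C@H]1C[C@H]2C[C@@H]([C@@H]1C)C2(C)C)[C@@H](OCOC)C=C | intermediate (not isolated)
16 | methyl (2E,7S,8S)-2-(2,2-dimethoxyethyl)-7-hydroxy-8-(methoxymethoxy)-6-methylidenedeca-2,9-dienoate (5S,6S, syn) | COC(OC)C/C(C(=O)OC)=C\CCC(=C)[C@H](O)[C@@H](OCOC)C=C | intermediate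
17 | C5 TBDPS ether of 16 | COC(OC)C/C(C(=O)OC)=C\CCC(=C)[C@H](O[Si](c1ccccc1)(c1ccccc1)C(C)(C)C)[C@@H](OCOC)C=C | intermediate
18 | C6 alcohol, methyl (2E,7S,8S)-7-(tert-butyldiphenylsilyloxy)-2-(2,2-dimethoxyethyl)-8-hydroxy-6-methylidenedeca-2,9-dienoate | COC(OC)C/C(C(=O)OC)=C\CCC(=C)[C@H](O[Si](c1ccccc1)(c1ccccc1)C(C)(C)C)[C@@H](O)C=C | intermediate
19 | 2-(bromomethyl)prop-2-enoic acid | C=C(CBr)C(=O)O | starting material
20 | C6 2-(bromomethyl)acrylate of 18 | COC(OC)C/C(C(=O)OC)=C\CCC(=C)[C@H](O[Si](c1ccccc1)(c1ccccc1)C(C)(C)C)[C@@H](OC(=O)C(=C)CBr)C=C | intermediate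
21 | (5S,6S)-3-(bromomethyl)butenolide with C8 dimethyl acetal | COC(OC)C/C(C(=O)OC)=C\CCC(=C)[C@H](O[Si](c1ccccc1)(c1ccccc1)C(C)(C)C)[C@H]1OC(=O)C(CBr)=C1 | intermediate
22 | (5S,6S)-3-(bromomethyl)butenolide with C8 aldehyde (key-step precursor) | O=CC/C(C(=O)OC)=C\CCC(=C)[C@H](O[Si](c1ccccc1)(c1ccccc1)C(C)(C)C)[C@H]1OC(=O)C(CBr)=C1 | intermediate
23 | C13 allylindium bromide of 22, drawn as the dibromoindium component of the sesquibromide | O=CC/C(C(=O)OC)=C\CCC(=C)[C@H](O[Si](c1ccccc1)(c1ccccc1)C(C)(C)C)[C@H]1OC(=O)C(C[In](Br)Br)=C1 | intermediate (not isolated)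
24 | ten-membered trans-fused α-methylene-γ-lactone, (5S,6S,7R,8S), free C8 hydroxyl, C5 OTBDPS, C2 and C9 cis on C1=C10 (CIP E) (key-step product) | C=C1C(=O)O[C@H]2[C@H]1[C@@H](O)C/C(C(=O)OC)=C\CCC(=C)[C@@H]2O[Si](c1ccccc1)(c1ccccc1)C(C)(C)C | intermediate
25 | angelic acid, (2Z)-2-methylbut-2-enoic acid | C/C=C(/C)C(=O)O | starting material
26 | (5S,6S,7R,8R)-8-angelate, C5 OTBDPS | C=C1C(=O)O[C@H]2[C@H]1[C@H](OC(=O)/C(C)=C\C)C/C(C(=O)OC)=C\CCC(=C)[C@@H]2O[Si](c1ccccc1)(c1ccccc1)C(C)(C)C | intermediate
27 | CNP0163095.1, (5S,6S,7R,8R)-8-angeloyloxy-5-hydroxygermacra-1(10),4(15),11(13)-trien-12,6-olid-14-oic acid methyl ester | C=C1C(=O)O[C@H]2[C@H]1[C@H](OC(=O)/C(C)=C\C)C/C(C(=O)OC)=C\CCC(=C)[C@@H]2O | target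

Total step count: 15.
Longest linear sequence: 13 (steps 1, 3, 4, 5 and 7 to 15, from hex-5-en-1-ol).

Steps most likely to fail

Step 13. The ten-membered closure may be slower than intermolecular addition (oligomerisation) or than protonolysis of the allylindium by water.

Step 14. The oxyphosphonium ion may eliminate toward C9 to give a conjugated diene. It may also resist displacement at the hindered ring carbinol, or react by acyl transfer with retention.
The fallback inverts by redox instead of substitution.
- It sets out from 24. Dess–Martin periodinane with NaHCO3 would give the C8 ketone F1, which is not stored.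
- Luche reduction (NaBH4, CeCl3·7H2O, MeOH, −78 °C) should deliver hydride from the exposed side next to H7 and give the 8R alcohol F2.
- Yamaguchi angeloylation follows. The mixed anhydride is made from 25, 2,4,6-trichlorobenzoyl chloride and Et3N, and is heated in toluene at 80 °C without DMAP so that the Z alkene is kept.
- The route is rejoined at 26.
- The same retentive esterification applies if the tether should override the chair in step 13 and deliver the 8R alcohol directly.

Step 10. Acylation of the C6 hydroxyl next to the TBDPS ether may be slow, while the nucleophilic catalyst consumes the allylic bromide.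
The fallback brings in C13 only after the lactone ring exists.
- It sets out from 18. Acryloyl chloride and iPr2NEt would give the C6 acrylate F3.
- Ring-closing metathesis with the same ruthenium catalyst would give the unsubstituted butenolide F4.
- A PBu3-catalysed Morita–Baylis–Hillman reaction with aqueous formaldehyde would give the 3-(hydroxymethyl)butenolide F5.
- An Appel reaction (CBr4, PPh3) rejoins the route at 21.

Further compounds
F1 | step 14 | (5S,6S,7S)-8-oxo macrocyclic α-methylene lactone, C5 OTBDPS | C=C1C(=O)O[C@H]2[C@H]1C(=O)C/C(C(=O)OC)=C\CCC(=C)[C@@H]2O[Si](c1ccccc1)(c1ccccc1)C(C)(C)C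
F2 | step 14 | (5S,6S,7R,8R)-8-hydroxy macrocyclic α-methylene lactone, C5 OTBDPS | C=C1C(=O)O[C@H]2[C@H]1[C@H](O)C/C(C(=O)OC)=C\CCC(=C)[C@@H]2O[Si](c1ccccc1)(c1ccccc1)C(C)(C)C
F3 | step 10 | C6 acrylate of 18 | COC(OC)C/C(C(=O)OC)=C\CCC(=C)[C@H](O[Si](c1ccccc1)(c1ccccc1)C(C)(C)C)[C@@H](OC(=O)C=C)C=C
F4 | step 10 | (5S,6S)-butenolide unsubstituted at C11, C8 dimethyl acetal | COC(OC)C/C(C(=O)OC)=C\CCC(=C)[C@H](O[Si](c1ccccc1)(c1ccccc1)C(C)(C)C)[C@H]1OC(=O)C=C1
F5 | step 10 | (5S,6S)-3-(hydroxymethyl)butenolide, C8 dimethyl acetal | COC(OC)C/C(C(=O)OC)=C\CCC(=C)[C@H](O[Si](c1ccccc1)(c1ccccc1)C(C)(C)C)[C@H]1OC(=O)C(CO)=C1
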